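**Plan**
Ring labels: A is the monohydroxy ring, B the para-phenylene, C the catechol ring, D the meta-phenylene.
Cuts, in order: the two ring C O–CH3 bonds and three placeholder C–halogen bonds; the bond from the ring B oxygen to the ring A carbon next to C–OH, which opens the 18-membered ring; the two ArCH2–CH2Ar bridges, each as a Wittig C=C; the O–C(ring D) bond of the ring C–O–ring D ether.
Enabling feature: on ring A the ether oxygen to ring B sits on the carbon adjacent to the hydroxyl-bearing carbon, and the ethylene bridge is para to that hydroxyl. Oxidising a 4-alkyl-2,6-dihalophenol in the presence of a second phenol oxygen leaves exactly this ortho-aryloxyphenol pattern.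
Forward: all four benzene rings are bought. C and D are joined first by copper O-arylation, B is attached to C and then A to D by Wittig reactions, and both alkenes are saturated together. The only ring formed is the macrocycle, closed by anodic oxidation.
Stereochemistry: the target has no stereocentre and no C=C. The alkene mixtures converge on reduction, and the transient quaternary carbon of the dienone is erased by zinc.

Key step: step 12

Remark: both Wittig products are carried on as E/Z mixtures, so their SMILES bear no double-bond descriptor.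

**Step 1**
Reactants: 1 3,5-dichloro-4-hydroxybenzaldehyde
Product: 2 4-(benzyloxy)-3,5-dichlorobenzaldehyde
Conditions: BnBr, K2CO3, DMF, 60 °C
Reagents that add atoms: benzyl bromide, BrCc1ccccc1
Why: Williamson ether synthesis, in which K2CO3 fully ionises the acidic dihalophenol and its oxygen is benzylated, so that the later phosphonium salt cannot collapse to a quinone methide when treated with base.

**Step 2**
Reactants: 2 4-(benzyloxy)-3,5-dichlorobenzaldehyde
Product: 3 [4-(benzyloxy)-3,5-dichlorophenyl]methanol
Conditions: NaBH4, MeOH–THF, 0 °C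
Reagents that add atoms: none
Why: Borohydride reduction of an aromatic aldehyde, which leaves aryl chlorides and the benzyl ether untouched.

**Step 3**
Reactants: 3 [4-(benzyloxy)-3,5-dichlorophenyl]methanol
Product: 4 [4-(benzyloxy)-3,5-dichlorobenzyl]triphenylphosphonium bromide (ring B salt)
Conditions: PPh3·HBr, MeCN, reflux
Reagents that add atoms: triphenylphosphine hydrobromide, Br.c1ccc(cc1)P(c1ccccc1)c1ccccc1
Why: Direct phosphonium salt formation from a benzylic alcohol by acid-promoted nucleophilic substitution, in which the hydroxyl is activated by the acid and PPh3 takes the benzylic carbon, while this mild acid does not protonate the weakly basic, hindered benzyl aryl ether.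

**Step 4**
Reactants: 5 3,5-dibromo-4-hydroxybenzaldehyde
Product: 6 4-(benzyloxy)-3,5-dibromobenzaldehyde
Conditions: BnBr, K2CO3, DMF, 60 °C
Reagents that add atoms: benzyl bromide, BrCc1ccccc1
Why: Williamson ether synthesis on the ionised dibromophenol, for the same reason as in step 1.

**Step 5**
Reactants: 6 4-(benzyloxy)-3,5-dibromobenzaldehyde
Product: 7 [4-(benzyloxy)-3,5-dibromophenyl]methanol
Conditions: NaBH4, MeOH–THF, 0 °C
Reagents that add atoms: none
Why: Borohydride reduction of the aldehyde, which does not affect aryl bromides.

**Step 6**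
Reactants: 7 [4-(benzyloxy)-3,5-dibromophenyl]methanol
Product: 8 [4-(benzyloxy)-3,5-dibromobenzyl]triphenylphosphonium bromide (ring A salt)
Conditions: PPh3·HBr, MeCN, reflux
Reagents that add atoms: triphenylphosphine hydrobromide, Br.c1ccc(cc1)P(c1ccccc1)c1ccccc1
Why: The same acid-promoted substitution of a benzylic alcohol by PPh3 as in step 3, with aryl bromides inert to phosphine in the absence of a metal.

**Step 7**
Reactants: 9 2-hydroxy-3,4-dimethoxybenzaldehyde; 10 2-(3-bromophenyl)-1,3-dioxolane
Product: 11 2-[3-(1,3-dioxolan-2-yl)phenoxy]-3,4-dimethoxybenzaldehyde (ring C–O–ring D core)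
Conditions: CuI (cat.), picolinic acid (cat.), K3PO4, DMSO, 90 °C
Reagents that add atoms: none
Why: Ligand-accelerated Ullmann diaryl ether synthesis, in which picolinic acid keeps copper active towards phenols substituted at both ortho positions, and the non-enolisable aldehyde and the base-stable dioxolane survive K3PO4.

**Step 8**
Reactants: 4 ring B phosphonium bromide; 11 ring C–O–ring D core
Product: 14 3-(6-{2-[4-(benzyloxy)-3,5-dichlorophenyl]ethenyl}-2,3-dimethoxyphenoxy)benzaldehyde (E/Z mixture), via ring B ylide 12 (not isolated), via stilbene acetal 13 (not isolated)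
Conditions: K2CO3, 18-crown-6 (cat.), CH2Cl2, reflux; then 1 M HCl, THF, rt
Reagents that add atoms: water, O
Why: Wittig olefination of the only free aldehyde by the semi-stabilised benzylic ylide, followed by acid-catalysed acetal hydrolysis that unmasks the ring D aldehyde only after ring B is in place, the alkene geometry being irrelevant because step 10 removes it.

**Step 9**
Reactants: 8 ring A phosphonium bromide; 14 ring D aldehyde
Product: 16 open bis-stilbene with a 4-benzyloxy-3,5-dibromostyryl group on ring D and a 4-benzyloxy-3,5-dichlorostyryl group on ring C (E/Z mixture at both alkenes), via ring A ylide 15 (not isolated)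
Conditions: K2CO3, 18-crown-6 (cat.), CH2Cl2, reflux
Reagents that add atoms: none
Why: A second Wittig olefination, now at the unhindered ring D aldehyde, with a carbonate base too weak to disturb aryl halides or benzyl ethers.

**Step 10**
Reactants: 16 open bis-stilbene
Product: 17 open bis(bibenzyl) dibenzyl ether (both bridges CH2–CH2)
Conditions: TsNHNH2 (excess, in portions), NaOAc, THF–H2O, reflux
Reagents that add atoms: none
Why: Diimide reduction, in which HN=NH released from the sulfonyl hydrazide delivers two hydrogens to each C=C through a concerted cyclic transition state and does not cleave the C–Br, C–Cl or O–benzyl bonds that hydrogenation over palladium would.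

**Step 11**
Reactants: 17 open bis(bibenzyl) dibenzyl ether
Product: 18 2,6-dibromo-4-[2-(3-{6-[2-(3,5-dichloro-4-hydroxyphenyl)ethyl]-2,3-dimethoxyphenoxy}phenyl)ethyl]phenol (open bis(dihalophenol))
Conditions: BCl3, pentamethylbenzene, CH2Cl2, −78 °C; then H2O
Reagents that add atoms: none
Why: Lewis-acid debenzylation with a cation scavenger, in which BCl3 ionises each O–benzyl bond (helped by the good dihalophenoxide leaving group), pentamethylbenzene traps the benzyl cation by Friedel–Crafts alkylation, and methyl ethers and aryl halides are not attacked at −78 °C.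

**Step 12**
Reactants: 18 open bis(dihalophenol)
Product: 20 macrocyclic diaryl ether, being marchantin H ring C dimethyl ether with Br on ring A ortho to the hydroxyl and Cl on both ring B carbons flanking the new ether oxygen, via methoxydienone macrocycle 19 (not isolated)
Conditions: glassy-carbon anode, Pt cathode, undivided cell, LiClO4 (0.1 M), MeOH–CH2Cl2, slow addition of 18 (about 1 mM), anode held at the foot of the first wave of 18, 2 F/mol, rt; then Zn, AcOH–THF, rt
Reagents that add atoms: methanol, CO (its methoxy group stands in 19 only and leaves again in the zinc stage)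
Why: Loss of two electrons and a proton from the ring A dibromophenol gives a phenoxonium ion, the ring B phenol oxygen adds to one of its two equivalent bromine-bearing ortho carbons, bromide departs, and methanol is taken up at the alkyl-bearing para carbon to give 4-methoxycyclohexa-2,5-dienone 19, which zinc in acetic acid returns to the phenol with loss of methanol. This is the oxidative C–O coupling of ortho,ortho'-dihalophenols, established at an anode for diaryl ethers and with Tl(NO3)3 for macrocyclic diaryl ethers, in both cases followed by zinc reduction. The 18-membered ring closes by attack of a tethered oxygen nucleophile on a cationic ring carbon (ipso replacement of bromide), and slow addition into dilute electrolyte favours this over intermolecular coupling. No stereocentre is retained, since the quaternary carbon of 19 forms racemic and is flattened again by zinc. The step needs the right direction (ring A oxidised, ring B as nucleophile), C–O rather than C–C coupling, and an untouched ring C: bromine makes ring A easier to oxidise than chlorinated ring B and is the better leaving group, all four ortho and both para positions are blocked, and the anode stays below the onset of the dimethoxyarene. Material that merely adds methanol at the para carbon falls back to 18 in the zinc stage and can be resubmitted, and any stray ring bromination by anodically formed bromine is erased in step 13.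

**Step 13**
Reactants: 20 halogenated macrocycle
Product: 21 marchantin H ring C dimethyl ether
Conditions: H2, 10% Pd/C, Et3N, MeOH–EtOAc, rt
Reagents that add atoms: none
Why: Catalytic hydrodehalogenation, in which zerovalent palladium inserts into the C–Br and both C–Cl bonds and H2 replaces each halogen by hydrogen with Et3N as acid acceptor, while diaryl ethers, methyl ethers and the bibenzyl bridges are inert.

**Step 14**
Reactants: 21 marchantin H ring C dimethyl ether
Product: 22 marchantin H
Conditions: BBr3, CH2Cl2, −78 °C to rt; then H2O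
Reagents that add atoms: none
Why: BBr3 demethylation of aryl methyl ethers, in which boron binds each methoxy oxygen, bromide removes the methyl group by SN2 and hydrolysis frees the catechol, whereas the diaryl ethers offer no sp3 carbon for attack.

**Compound list**
1 | 3,5-dichloro-4-hydroxybenzaldehyde | O=Cc1cc(Cl)c(O)c(Cl)c1 | starting material
2 | 4-(benzyloxy)-3,5-dichlorobenzaldehyde | O=Cc1cc(Cl)c(OCc2ccccc2)c(Cl)c1 | intermediate
3 | [4-(benzyloxy)-3,5-dichlorophenyl]methanol | OCc1cc(Cl)c(OCc2ccccc2)c(Cl)c1 | intermediate
4 | [4-(benzyloxy)-3,5-dichlorobenzyl]triphenylphosphonium bromide | [Br-].Clc1cc(C[P+](c2ccccc2)(c2ccccc2)c2ccccc2)cc(Cl)c1OCc1ccccc1 | intermediate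
5 | 3,5-dibromo-4-hydroxybenzaldehyde | O=Cc1cc(Br)c(O)c(Br)c1 | starting material
6 | 4-(benzyloxy)-3,5-dibromobenzaldehyde | O=Cc1cc(Br)c(OCc2ccccc2)c(Br)c1 | intermediate
7 | [4-(benzyloxy)-3,5-dibromophenyl]methanol | OCc1cc(Br)c(OCc2ccccc2)c(Br)c1 | intermediate
8 | [4-(benzyloxy)-3,5-dibromobenzyl]triphenylphosphonium bromide | [Br-].Brc1cc(C[P+](c2ccccc2)(c2ccccc2)c2ccccc2)cc(Br)c1OCc1ccccc1 | intermediate
9 | 2-hydroxy-3,4-dimethoxybenzaldehyde | O=Cc1ccc(OC)c(OC)c1O | starting material
10 | 2-(3-bromophenyl)-1,3-dioxolane | Brc1cccc(c1)C1OCCO1 | starting material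
11 | 2-[3-(1,3-dioxolan-2-yl)phenoxy]-3,4-dimethoxybenzaldehyde | O=Cc1ccc(OC)c(OC)c1Oc1cccc(c1)C1OCCO1 | intermediate
12 | [4-(benzyloxy)-3,5-dichlorobenzylidene]triphenylphosphorane (ring B ylide) | Clc1cc(C=P(c2ccccc2)(c2ccccc2)c2ccccc2)cc(Cl)c1OCc1ccccc1 | intermediate
13 | 2-[3-(6-{2-[4-(benzyloxy)-3,5-dichlorophenyl]ethenyl}-2,3-dimethoxyphenoxy)phenyl]-1,3-dioxolane (E/Z) | C1COC(O1)c1cccc(c1)Oc1c(OC)c(OC)ccc1C=Cc1cc(Cl)c(OCc2ccccc2)c(Cl)c1 | intermediate
14 | 3-(6-{2-[4-(benzyloxy)-3,5-dichlorophenyl]ethenyl}-2,3-dimethoxyphenoxy)benzaldehyde (E/Z) | O=Cc1cccc(c1)Oc1c(OC)c(OC)ccc1C=Cc1cc(Cl)c(OCc2ccccc2)c(Cl)c1 | intermediate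
15 | [4-(benzyloxy)-3,5-dibromobenzylidene]triphenylphosphorane (ring A ylide) | Brc1cc(C=P(c2ccccc2)(c2ccccc2)c2ccccc2)cc(Br)c1OCc1ccccc1 | intermediate
16 | open bis-stilbene dibenzyl ether (E/Z at both alkenes) | Brc1cc(cc(Br)c1OCc1ccccc1)C=Cc1cccc(c1)Oc1c(OC)c(OC)ccc1C=Cc1cc(Cl)c(OCc2ccccc2)c(Cl)c1 | intermediate
17 | open bis(bibenzyl) dibenzyl ether | Brc1cc(cc(Br)c1OCc1ccccc1)CCc1cccc(c1)Oc1c(OC)c(OC)ccc1CCc1cc(Cl)c(OCc2ccccc2)c(Cl)c1 | intermediate
18 | open bis(dihalophenol), ring C dimethyl ether | Oc1c(Br)cc(cc1Br)CCc1cccc(c1)Oc1c(OC)c(OC)ccc1CCc1cc(Cl)c(O)c(Cl)c1 | intermediate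
19 | macrocyclic 2-aryloxy-6-bromo-4-methoxycyclohexa-2,5-dienone (racemic at the methoxy-bearing carbon) | O=C1C(Br)=CC2(OC)C=C1Oc1c(Cl)cc(cc1Cl)CCc1ccc(OC)c(OC)c1Oc1cccc(c1)CC2 | intermediate
20 | bromo-dichloro macrocyclic diaryl ether, ring C dimethyl ether | Oc1c(Br)cc2cc1Oc1c(Cl)cc(cc1Cl)CCc1ccc(OC)c(OC)c1Oc1cccc(c1)CC2 | intermediate
21 | marchantin H ring C dimethyl ether | Oc1ccc2cc1Oc1ccc(cc1)CCc1ccc(OC)c(OC)c1Oc1cccc(c1)CC2 | intermediate
22 | marchantin H | Oc1ccc2cc1Oc1ccc(cc1)CCc1ccc(O)c(O)c1Oc1cccc(c1)CC2 | target

**Count**
Total steps: 14.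
Longest linear sequence: 10 (steps 1, 2, 3, 8, 9, 10, 11, 12, 13, 14).

**Steps most likely to fail**

**Step 12.** Chain growth between molecules may outrun ring closure. Ring C may be oxidised alongside ring A. The coupling may also run in the reverse direction.

The fallback closes the same ring A–O–ring B bond by nucleophilic aromatic substitution instead of oxidation. It sets out from 14 and rejoins the route at 21.
- Commercial 3-fluoro-4-nitrobenzyl bromide and PPh3 in toluene should give (3-fluoro-4-nitrobenzyl)triphenylphosphonium bromide F1.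
- With K2CO3 and 18-crown-6 in CH2Cl2 this forms (3-fluoro-4-nitrobenzylidene)triphenylphosphorane F2, which olefinates 14 to the fluoronitro bis-stilbene F3.
- Diimide from KO2CN=NCO2K and AcOH at rt is chosen because it brings no sulfinate or hydrazide nucleophile near the activated fluoride. It should saturate both alkenes to the fluoronitro bis(bibenzyl) benzyl ether F4.
- BCl3 and pentamethylbenzene free the ring B phenol, giving the fluoronitro dichlorophenol F5.
- K2CO3 in dilute DMF should close the 18-membered ring by displacing the fluoride ortho to the nitro group, giving the nitro-dichloro macrocycle F6.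
- H2, Pd/C and Et3N reduce the nitro group and remove both chlorines, giving the ring A aniline macrocycle F7.
- NaNO2 in aqueous H2SO4 gives the macrocyclic diazonium hydrogensulfate F8. Sandmeyer-type hydroxylation with Cu2O and Cu(NO3)2 in water then gives 21.

**Step 7.** The phenol of 9 is flanked on both sides, hydrogen-bonded to its aldehyde and able to chelate copper. O-arylation may therefore stall while the aryl bromide is consumed by reduction or homocoupling.

The fallback reverses the polarity of the bond formation. It sets out from 10 and rejoins the route at 11.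
- Hydroxylation of 10 with Pd2(dba)3, tBuXPhos and KOH in dioxane–H2O, with a neutral work-up, should give 3-(1,3-dioxolan-2-yl)phenol F9.
- The unhindered phenoxide of F9 then displaces fluoride from commercial 2-fluoro-3,4-dimethoxybenzaldehyde (K2CO3, DMF, 120 °C). This is an SNAr activated by the ortho formyl group, and it gives 11.

**Step 11.** The two hindered, weakly basic benzyl ethers may ionise only on warming. At that point the crowded middle methoxy group of ring C could be lost, which would unmask an easily oxidised phenol before the electrolysis.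

The fallback replaces electrophilic activation of the ether oxygen by SN2 displacement at the benzylic carbon. It sets out from 17 and rejoins the route at 18.
- NaSEt in DMF at about 60 °C, followed by dilute acid, should expel the two dihalophenoxides.
- These are far better leaving groups than the alkoxyphenoxides that demethylation of ring C would have to release.

**Further compounds**
F1 | step 12 | (3-fluoro-4-nitrobenzyl)triphenylphosphonium bromide | [Br-].[O-][N+](=O)c1ccc(C[P+](c2ccccc2)(c2ccccc2)c2ccccc2)cc1F
F2 | step 12 | (3-fluoro-4-nitrobenzylidene)triphenylphosphorane | [O-][N+](=O)c1ccc(C=P(c2ccccc2)(c2ccccc2)c2ccccc2)cc1F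
F3 | step 12 | fluoronitro bis-stilbene (E/Z at both alkenes) | [O-][N+](=O)c1ccc(cc1F)C=Cc1cccc(c1)Oc1c(OC)c(OC)ccc1C=Cc1cc(Cl)c(OCc2ccccc2)c(Cl)c1
F4 | step 12 | fluoronitro bis(bibenzyl) benzyl ether | [O-][N+](=O)c1ccc(cc1F)CCc1cccc(c1)Oc1c(OC)c(OC)ccc1CCc1cc(Cl)c(OCc2ccccc2)c(Cl)c1
F5 | step 12 | fluoronitro dichlorophenol | [O-][N+](=O)c1ccc(cc1F)CCc1cccc(c1)Oc1c(OC)c(OC)ccc1CCc1cc(Cl)c(O)c(Cl)c1
F6 | step 12 | nitro-dichloro macrocycle | [O-][N+](=O)c1ccc2cc1Oc1c(Cl)cc(cc1Cl)CCc1ccc(OC)c(OC)c1Oc1cccc(c1)CC2
F7 | step 12 | ring A aniline macrocycle | Nc1ccc2cc1Oc1ccc(cc1)CCc1ccc(OC)c(OC)c1Oc1cccc(c1)CC2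
F8 | step 12 | macrocyclic diazonium hydrogensulfate | N#[N+]c1ccc2cc1Oc1ccc(cc1)CCc1ccc(OC)c(OC)c1Oc1cccc(c1)CC2.OS(=O)(=O)[O-]
F9 | step 7 | 3-(1,3-dioxolan-2-yl)phenol | Oc1cccc(c1)C1OCCO1
F0 | step 11 | none | none
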